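The α-methylene-γ-butyrolactone (ring O–C12–C11–C7–C6) is disconnected into 2-bromoacrylic acid and the C6=C7 bond of a linear (E,E)-dienynol, whose C4=C5–C6=C7 diene later supplies the ring C4=C5 alkene. One palladium-catalysed Larock-type heteroannulation forges C11–C7 by carbopalladation and O–C6 by carboxylate capture of the C4–C5–C6 allyl unit, setting C6 and C7 under direction of the free C8 carbinol. The precursor carries C8, C10 (chiral pool) and a silyl-capped C2≡C3 alkyne. Afterwards the ten-membered carbocycle is closed at C1–C2 by chromium-mediated iodoalkyne–aldehyde coupling, and the 3(2H)-furanone by gold-catalysed cyclisation of the α'-hydroxy ynone.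

Key step: step 10

Remark on numbering: germacrane numbers are used throughout: C1 ketone carbon, C2=C3 furanone alkene, C4 (bearing C15H2OAc)=C5, C6 (lactone oxygen), C7, C8 (methacrylate), C9, C10 (quaternary, methyl C14), C11(=C13H2)–C12 of the lactone. All intermediates from 18 on are (6R,7R,8S,10R), with C3 and C6 cis on C4=C5.
Remark on reagents: Cy2BH is taken as a separately prepared reagent; compounds 1, 5, 6, 9 and 17 are taken as commercial.

Step 1
Reactants: 1 (R)-citramalic acid
Product: 2 (2R)-2-methylbutane-1,2,4-triol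
Conditions: BH3·SMe2, B(OMe)3, THF, 0 °C to rt; then MeOH
Reagents that add atoms: none
Why: Borane reduction of both carboxylic acids through acyloxyboranes should give the triol and leaves the chiral-pool carbinol (later C10) untouched.

Step 2
Reactants: 2 (2R)-2-methylbutane-1,2,4-triol
Product: 3 2-[(4R)-2,2,4-trimethyl-1,3-dioxolan-4-yl]ethanol
Conditions: 2,2-dimethoxypropane, TsOH (cat.), acetone, rt
Reagents that add atoms: 2,2-dimethoxypropane COC(C)(C)OC
Why: Acetonide formation under thermodynamic control should favour the five-membered dioxolane across the vicinal primary/tertiary diol, leaving only the future C8 hydroxyl free.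

Step 3
Reactants: 3 2-[(4R)-2,2,4-trimethyl-1,3-dioxolan-4-yl]ethanol
Product: 4 2-[(4R)-2,2,4-trimethyl-1,3-dioxolan-4-yl]acetaldehyde
Conditions: Dess–Martin periodinane, pyridine, CH2Cl2, 0 °C to rt
Reagents that add atoms: none
Why: Dess–Martin oxidation under buffered, non-basic conditions should give the β-alkoxy aldehyde without β-elimination.

Step 4
Reactants: 5 ethyl (triphenylphosphoranylidene)acetate; 6 3-(trimethylsilyl)prop-2-ynal
Product: 8 ethyl (2Z)-2-bromo-5-(trimethylsilyl)pent-2-en-4-ynoate, via bromo ylide 7 (not isolated)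
Conditions: NBS, CH2Cl2, −20 °C; then 6, −20 °C to rt
Reagents that add atoms: N-bromosuccinimide O=C1CCC(=O)N1Br
Why: Bromination of the stabilised ylide followed by Wittig olefination of the ynal should place the ester trans to the alkynyl group, so that bromine (the later C3 position) and C6 are cis on C4=C5.

Step 5
Reactants: 8 ethyl (2Z)-2-bromo-5-(trimethylsilyl)pent-2-en-4-ynoate; 9 ethynyl(triisopropyl)silane
Product: 10 ethyl (2E)-5-(trimethylsilyl)-2-[(triisopropylsilyl)ethynyl]pent-2-en-4-ynoate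
Conditions: PdCl2(PPh3)2 (3 mol%), CuI (6 mol%), i-Pr2NH, THF, rt
Reagents that add atoms: none
Why: Sonogashira coupling of the α-bromo enoate proceeds with retention of alkene geometry and installs C2≡C3 as a triisopropylsilyl-capped alkyne.

Step 6
Reactants: 10 ethyl (2E)-5-(trimethylsilyl)-2-[(triisopropylsilyl)ethynyl]pent-2-en-4-ynoate
Product: 11 (2E)-5-(trimethylsilyl)-2-[(triisopropylsilyl)ethynyl]pent-2-en-4-yn-1-ol
Conditions: i-Bu2AlH (2.2 equiv), CH2Cl2, −78 °C
Reagents that add atoms: none
Why: 1,2-Reduction of the conjugated ester with the aluminium hydride should give the C15 allylic alcohol without touching the silyl alkynes.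

Step 7
Reactants: 11 (2E)-5-(trimethylsilyl)-2-[(triisopropylsilyl)ethynyl]pent-2-en-4-yn-1-ol
Product: 12 tert-butyl(dimethyl){[(2E)-5-(trimethylsilyl)-2-[(triisopropylsilyl)ethynyl]pent-2-en-4-yn-1-yl]oxy}silane
Conditions: TBSCl, imidazole, CH2Cl2, rt
Reagents that add atoms: tert-butyldimethylsilyl chloride CC(C)(C)[Si](C)(C)Cl
Why: Silyl ether formation protects C15–OH so that no allylic ester is present during the later palladium step.

Step 8
Reactants: 12 tert-butyl(dimethyl){[(2E)-5-(trimethylsilyl)-2-[(triisopropylsilyl)ethynyl]pent-2-en-4-yn-1-yl]oxy}silane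
Product: 13 tert-butyl(dimethyl){[(2E)-2-[(triisopropylsilyl)ethynyl]pent-2-en-4-yn-1-yl]oxy}silane
Conditions: K2CO3 (cat.), MeOH, 0 °C to rt
Reagents that add atoms: none
Why: Base-catalysed methanolysis should cleave the trimethylsilyl alkyne selectively, since the bulky triisopropylsilyl alkyne and the silyl ether are stable to these conditions.

Step 9
Reactants: 13 tert-butyl(dimethyl){[(2E)-2-[(triisopropylsilyl)ethynyl]pent-2-en-4-yn-1-yl]oxy}silane; 4 2-[(4R)-2,2,4-trimethyl-1,3-dioxolan-4-yl]acetaldehyde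
Product: 16 dienynol (2S,3E,5E)-6-{[(tert-butyldimethylsilyl)oxy]methyl}-1-[(4R)-2,2,4-trimethyl-1,3-dioxolan-4-yl]-8-(triisopropylsilyl)octa-3,5-dien-7-yn-2-ol, via alkenylborane 14 (not isolated), via alkenylzinc 15 (not isolated)
Conditions: Cy2BH, toluene, 0 °C to rt; Me2Zn, −78 °C; (+)-MIB (5 mol%); then 4, −20 °C to 0 °C
Reagents that add atoms: none
Why: syn-Hydroboration of the terminal alkyne fixes the (E)-C6=C7 geometry, boron-to-zinc exchange gives the alkenylzinc, and its amino-alcohol-catalysed asymmetric addition to 4 (catalytic asymmetric alkenylzinc addition) should set C8 as (S) by ligand-controlled delivery to the Re face of the aldehyde.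

Step 10
Reactants: 16 dienynol (2S,3E,5E)-6-{[(tert-butyldimethylsilyl)oxy]methyl}-1-[(4R)-2,2,4-trimethyl-1,3-dioxolan-4-yl]-8-(triisopropylsilyl)octa-3,5-dien-7-yn-2-ol; 17 2-bromoprop-2-enoic acid (2-bromoacrylic acid)
Product: 18 (4R,5R)-5-[(1E)-2-{[(tert-butyldimethylsilyl)oxy]methyl}-4-(triisopropylsilyl)but-1-en-3-yn-1-yl]-4-{(1S)-1-hydroxy-2-[(4R)-2,2,4-trimethyl-1,3-dioxolan-4-yl]ethyl}-3-methylideneoxolan-2-one
Conditions: Pd(OAc)2 (10 mol%), n-Bu4NCl (1 equiv), NaHCO3 (3 equiv), 17 (2 equiv, slow addition), DMF, 70 °C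
Reagents that add atoms: none
Why: Oxidative addition of zerovalent palladium into the C–Br bond of 17 (as its carboxylate) gives a 1-carboxyvinyl divalent palladium species that inserts the diene of 16 at C7, the only diene terminus that is not fully substituted, forming C11–C7 and an η3-allyl over C6–C5–C4; the palladium-bound carboxylate then closes a six-membered oxapalladacycle and C–O reductive elimination at C6 forms the lactone and returns zerovalent palladium. The closest known reaction type is the Larock heteroannulation of 1,3-dienes by aryl or vinylic halides that carry a carboxylic acid, run here ligand-free with chloride. The lactone ring closes as a (3+2) annulation whose ring-forming event is a 5-exo attack of oxygen on the allyl terminus C6, so that C4=C5 ends outside the new ring. C7 should be set by the C8 carbinol, because in the conformer with H8 eclipsing the alkene the hydroxyl-coordinated palladium delivers the vinyl group to the face syn to OH and anti to the bulky C9 branch; C6 follows from syn carbopalladation of the (E)-C6=C7 bond and inner-sphere C–O formation with retention, which gives the trans lactone (H6 and H7 anti). The step needs site selectivity for the diene over the alkyne and retention of the C4=C5 geometry; the triisopropylsilyl group shields the alkyne, and in the allyl intermediate the slim alkynyl group keeps the anti position while CH2OTBS stays syn, so C3 and C6 should remain cis.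

Step 11
Reactants: 18 (4R,5R)-5-[(1E)-2-{[(tert-butyldimethylsilyl)oxy]methyl}-4-(triisopropylsilyl)but-1-en-3-yn-1-yl]-4-{(1S)-1-hydroxy-2-[(4R)-2,2,4-trimethyl-1,3-dioxolan-4-yl]ethyl}-3-methylideneoxolan-2-one
Product: 19 C8 methacrylate of 18 (C15–OTBS, C10/C1 acetonide, C3–TIPS)
Conditions: methacrylic anhydride, Et3N, DMAP (cat.), CH2Cl2, 0 °C to rt
Reagents that add atoms: methacrylic anhydride C=C(C)C(=O)OC(=O)C(C)=C
Why: DMAP-catalysed acylation of the only free hydroxyl (C8) installs the methacrylate with retention of configuration.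

Step 12
Reactants: 19 C8 methacrylate of 18
Product: 20 C15 alcohol (19 without the tert-butyldimethylsilyl group)
Conditions: HF·pyridine, pyridine, THF, 0 °C to rt
Reagents that add atoms: none
Why: Buffered fluoride desilylation should cleave the primary silyl ether while the alkynylsilane, acetonide, lactone and methacrylate survive.

Step 13
Reactants: 20 C15 alcohol
Product: 21 C15 acetate (C8 methacrylate, C10/C1 acetonide, C3–TIPS)
Conditions: Ac2O, pyridine, DMAP (cat.), CH2Cl2, 0 °C
Reagents that add atoms: acetic anhydride CC(=O)OC(C)=O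
Why: Acetylation of the primary allylic alcohol installs the C15 acetate after the last zerovalent palladium step.

Step 14
Reactants: 21 C15 acetate
Product: 22 1-iodoalkyne (21 with iodine in place of the triisopropylsilyl group on C2)
Conditions: AgF, NIS, MeCN, rt, dark
Reagents that add atoms: N-iodosuccinimide O=C1CCC(=O)N1I
Why: Fluoride-assisted, silver-mediated desilylative iodination should convert the triisopropylsilyl alkyne directly into the iodoalkyne needed for chromium insertion.

Step 15
Reactants: 22 1-iodoalkyne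
Product: 23 C10,C1-diol (22 without the acetonide)
Conditions: AcOH/H2O (4:1), 40 °C
Reagents that add atoms: none
Why: Mild aqueous acid hydrolysis of the dioxolane should free the tertiary C10 and primary C1 hydroxyls without cleaving the acetate, methacrylate or lactone.

Step 16
Reactants: 23 C10,C1-diol
Product: 24 α-hydroxy aldehyde (C1 aldehyde, C10 tertiary alcohol, C2 iodoalkyne)
Conditions: TEMPO (10 mol%), PhI(OAc)2, CH2Cl2, rt
Reagents that add atoms: none
Why: Oxoammonium (TEMPO) oxidation is selective for the primary alcohol and should give the non-enolisable α-hydroxy aldehyde.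

Step 17
Reactants: 24 α-hydroxy aldehyde
Product: 25 ten-membered cyclic enynediol (C1 carbinol as epimer mixture, C10 tertiary alcohol, C2≡C3 in the ring)
Conditions: CrCl2 (8 equiv), NiCl2 (1 mol%), THF, rt, 0.002 M
Reagents that add atoms: none
Why: Nozaki–Hiyama–Kishi coupling, in which divalent chromium inserts into the C–I bond and the alkynylchromium adds to the aldehyde under high dilution, should close the carbocycle at C1–C2; the C1 configuration is irrelevant because it is oxidised next.

Step 18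
Reactants: 25 ten-membered cyclic enynediol
Product: 26 cyclic α'-hydroxy ynone (C1 ketone, C10 tertiary alcohol)
Conditions: Dess–Martin periodinane, pyridine, CH2Cl2, 0 °C
Reagents that add atoms: none
Why: Dess–Martin oxidation of the secondary propargylic alcohol should give the ynone, the tertiary hydroxyl being inert.

Step 19
Reactants: 26 cyclic α'-hydroxy ynone
Product: 27 CNP0179932.1 (15-O-acetyl furanoheliangolide, 6R,7R,8S,10R)
Conditions: Ph3PAuNTf2 (5 mol%), CH2Cl2, rt
Reagents that add atoms: none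
Why: Gold-catalysed 5-endo-dig hydroalkoxylation, in which the C10 hydroxyl adds anti to the activated alkyne at C3 and protodeauration follows, should give the 3(2H)-furanone and relieve the strain of the cycloalkyne.

Compound list
1 | (R)-citramalic acid, (2R)-2-hydroxy-2-methylbutanedioic acid | C[C@@](O)(CC(=O)O)C(=O)O | starting material
2 | (2R)-2-methylbutane-1,2,4-triol | C[C@@](O)(CCO)CO | intermediate
3 | 2-[(4R)-2,2,4-trimethyl-1,3-dioxolan-4-yl]ethanol | C[C@@]1(CCO)COC(C)(C)O1 | intermediate
4 | 2-[(4R)-2,2,4-trimethyl-1,3-dioxolan-4-yl]acetaldehyde | C[C@@]1(CC=O)COC(C)(C)O1 | intermediate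
5 | ethyl (triphenylphosphoranylidene)acetate | CCOC(=O)C=P(c1ccccc1)(c1ccccc1)c1ccccc1 | starting material
6 | 3-(trimethylsilyl)prop-2-ynal | C[Si](C)(C)C#CC=O | starting material
7 | ethyl bromo(triphenylphosphoranylidene)acetate | CCOC(=O)C(Br)=P(c1ccccc1)(c1ccccc1)c1ccccc1 | intermediate
8 | ethyl (2Z)-2-bromo-5-(trimethylsilyl)pent-2-en-4-ynoate | CCOC(=O)/C(Br)=C/C#C[Si](C)(C)C | intermediate
9 | ethynyl(triisopropyl)silane | C#C[Si](C(C)C)(C(C)C)C(C)C | starting material
10 | ethyl (2E)-5-(trimethylsilyl)-2-[(triisopropylsilyl)ethynyl]pent-2-en-4-ynoate | CCOC(=O)/C(C#C[Si](C(C)C)(C(C)C)C(C)C)=C/C#C[Si](C)(C)C | intermediate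
11 | (2E)-5-(trimethylsilyl)-2-[(triisopropylsilyl)ethynyl]pent-2-en-4-yn-1-ol | OC/C(C#C[Si](C(C)C)(C(C)C)C(C)C)=C/C#C[Si](C)(C)C | intermediate
12 | tert-butyl(dimethyl){[(2E)-5-(trimethylsilyl)-2-[(triisopropylsilyl)ethynyl]pent-2-en-4-yn-1-yl]oxy}silane | CC(C)(C)[Si](C)(C)OC/C(C#C[Si](C(C)C)(C(C)C)C(C)C)=C/C#C[Si](C)(C)C | intermediate
13 | tert-butyl(dimethyl){[(2E)-2-[(triisopropylsilyl)ethynyl]pent-2-en-4-yn-1-yl]oxy}silane | CC(C)(C)[Si](C)(C)OC/C(C#C[Si](C(C)C)(C(C)C)C(C)C)=C/C#C | intermediate
14 | (1E,3E)-dienyl(dicyclohexyl)borane from hydroboration of the terminal alkyne of 13 | CC(C)(C)[Si](C)(C)OC/C(C#C[Si](C(C)C)(C(C)C)C(C)C)=C/C=C/B(C1CCCCC1)C1CCCCC1 | intermediate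
15 | (1E,3E)-dienyl(methyl)zinc from 14 | CC(C)(C)[Si](C)(C)OC/C(C#C[Si](C(C)C)(C(C)C)C(C)C)=C/C=C/[Zn]C | intermediate
16 | (2S,3E,5E)-6-{[(tert-butyldimethylsilyl)oxy]methyl}-1-[(4R)-2,2,4-trimethyl-1,3-dioxolan-4-yl]-8-(triisopropylsilyl)octa-3,5-dien-7-yn-2-ol | CC(C)(C)[Si](C)(C)OC/C(C#C[Si](C(C)C)(C(C)C)C(C)C)=C/C=C/[C@@H](O)C[C@]1(C)COC(C)(C)O1 | intermediate
17 | 2-bromoprop-2-enoic acid | C=C(Br)C(=O)O | starting material
18 | (4R,5R)-5-[(1E)-2-{[(tert-butyldimethylsilyl)oxy]methyl}-4-(triisopropylsilyl)but-1-en-3-yn-1-yl]-4-{(1S)-1-hydroxy-2-[(4R)-2,2,4-trimethyl-1,3-dioxolan-4-yl]ethyl}-3-methylideneoxolan-2-one | CC(C)(C)[Si](C)(C)OC/C(C#C[Si](C(C)C)(C(C)C)C(C)C)=C/[C@H]1OC(=O)C(=C)[C@@H]1[C@@H](O)C[C@]2(C)COC(C)(C)O2 | intermediate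
19 | C8 methacrylate of 18 (6R,7R,8S,10R) | CC(C)(C)[Si](C)(C)OC/C(C#C[Si](C(C)C)(C(C)C)C(C)C)=C/[C@H]1OC(=O)C(=C)[C@@H]1[C@@H](OC(=O)C(C)=C)C[C@]2(C)COC(C)(C)O2 | intermediate
20 | C15 alcohol: 19 with free CH2OH on C4 | OC/C(C#C[Si](C(C)C)(C(C)C)C(C)C)=C/[C@H]1OC(=O)C(=C)[C@@H]1[C@@H](OC(=O)C(C)=C)C[C@]2(C)COC(C)(C)O2 | intermediate
21 | C15 acetate of 20 | CC(=O)OC/C(C#C[Si](C(C)C)(C(C)C)C(C)C)=C/[C@H]1OC(=O)C(=C)[C@@H]1[C@@H](OC(=O)C(C)=C)C[C@]2(C)COC(C)(C)O2 | intermediate
22 | 1-iodoalkyne: 21 with I in place of the triisopropylsilyl group | CC(=O)OC/C(C#CI)=C/[C@H]1OC(=O)C(=C)[C@@H]1[C@@H](OC(=O)C(C)=C)C[C@]2(C)COC(C)(C)O2 | intermediate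
23 | diol: 22 with free C10 tertiary and C1 primary hydroxyls | CC(=O)OC/C(C#CI)=C/[C@H]1OC(=O)C(=C)[C@@H]1[C@@H](OC(=O)C(C)=C)C[C@@](C)(O)CO | intermediate
24 | α-hydroxy aldehyde: 23 with C1 as CHO | CC(=O)OC/C(C#CI)=C/[C@H]1OC(=O)C(=C)[C@@H]1[C@@H](OC(=O)C(C)=C)C[C@@](C)(O)C=O | intermediate
25 | ten-membered cyclic enynediol (C1 carbinol epimers, C10 tertiary alcohol, ring C2≡C3, trans-fused lactone, C8 methacrylate, C15 acetate) | CC(=O)OC/C1=C/[C@H]2OC(=O)C(=C)[C@@H]2[C@@H](OC(=O)C(C)=C)C[C@@](C)(O)C(O)C#C1 | intermediate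
26 | cyclic α'-hydroxy ynone (C1 ketone of 25) | CC(=O)OC/C1=C/[C@H]2OC(=O)C(=C)[C@@H]2[C@@H](OC(=O)C(C)=C)C[C@@](C)(O)C(=O)C#C1 | intermediate
27 | CNP0179932.1 (6R,7R,8S,10R; 4Z) | C=C(C)C(=O)O[C@H]1C[C@@]2(C)OC(=CC2=O)/C(COC(C)=O)=C\[C@H]2OC(=O)C(=C)[C@H]12 | target

Total step count: 19. Longest linear sequence: 16 steps (steps 4 to 19, from 5 and 6).

Steps most likely to fail

Step 10. The carbopalladation may proceed with low or reversed facial selectivity at C7, because the acyclic allylic carbinol can react through conformers in which hydroxyl direction is lost. Insertion of the vinylpalladium species into the silyl alkyne may also compete. The fallback covers reversed induction. It sets out from 13 and 4 and inverts the stereochemical plan at C8. Step 9 is run with (−)-MIB to give the (8R)-dienynol F1. F1 is annulated with 17 under the conditions of step 10 to give the (6R,7R,8R)-hydroxy lactone F2. The methacrylate is then introduced with inversion at C8 by Mitsunobu esterification (methacrylic acid, PPh3, DIAD, toluene, 0 °C), which returns to the route at 19.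

Step 17. Oligomerisation and protodeiodination may outcompete closure of the strained ten-membered cycloalkyne. The fallback sets out from 24 and avoids a ring alkyne altogether. Ph3PAuNTf2-catalysed hydration of the iodoalkyne (H2O, dioxane) should give the α-iodomethyl enone aldehyde F3. A SmI2-promoted intramolecular Reformatsky reaction (THF, −78 °C, high dilution) should close the ring at C1–C2 to the β-hydroxy ketone F4. Dess–Martin oxidation gives the α'-hydroxy 1,3-diketone F5, and acid-catalysed cyclodehydration (TsOH, toluene) returns to the route at 27.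

Step 9. Enantiofacial control may erode, because zinc chelation by the β-oxygen of the unbranched aldehyde can open an unligated addition pathway and give C8 epimers. The fallback sets out from 13 and 4. The lithium acetylide of 13 (n-BuLi, THF, −78 °C) adds to 4 to give the propargylic alcohols F6 as both C8 epimers. Dess–Martin oxidation gives the ynone F7. Noyori-type transfer hydrogenation with RuCl(p-cymene)[(S,S)-TsDPEN] in i-PrOH should give the (S)-propargylic alcohol F8. Hydroxyl-directed trans-reduction with NaAlH2(OCH2CH2OMe)2 (THF, 0 °C) returns to the route at 16.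

Further compounds
F1 | step 10 | (2R,3E,5E)-6-{[(tert-butyldimethylsilyl)oxy]methyl}-1-[(4R)-2,2,4-trimethyl-1,3-dioxolan-4-yl]-8-(triisopropylsilyl)octa-3,5-dien-7-yn-2-ol (C8 epimer of 16) | CC(C)(C)[Si](C)(C)OC/C(C#C[Si](C(C)C)(C(C)C)C(C)C)=C/C=C/[C@H](O)C[C@]1(C)COC(C)(C)O1
F2 | step 10 | (6R,7R,8R)-hydroxy lactone (C8 epimer of 18) | CC(C)(C)[Si](C)(C)OC/C(C#C[Si](C(C)C)(C(C)C)C(C)C)=C/[C@H]1OC(=O)C(=C)[C@@H]1[C@H](O)C[C@]2(C)COC(C)(C)O2
F3 | step 17 | α-iodomethyl enone aldehyde (24 with C3 as ketone and C2 as CH2I) | CC(=O)OC/C(C(=O)CI)=C/[C@H]1OC(=O)C(=C)[C@@H]1[C@@H](OC(=O)C(C)=C)C[C@@](C)(O)C=O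
F4 | step 17 | ten-membered β-hydroxy ketone (C1 carbinol, C2 methylene, C3 ketone, C10 tertiary alcohol) | CC(=O)OC/C1=C/[C@H]2OC(=O)C(=C)[C@@H]2[C@@H](OC(=O)C(C)=C)C[C@@](C)(O)C(O)CC1=O
F5 | step 17 | ten-membered α'-hydroxy 1,3-diketone (C1 and C3 ketones) | CC(=O)OC/C1=C/[C@H]2OC(=O)C(=C)[C@@H]2[C@@H](OC(=O)C(C)=C)C[C@@](C)(O)C(=O)CC1=O
F6 | step 9 | propargylic alcohols, both C8 epimers (C6≡C7 analogue of 16) | CC(C)(C)[Si](C)(C)OC/C(C#C[Si](C(C)C)(C(C)C)C(C)C)=C/C#CC(O)C[C@]1(C)COC(C)(C)O1
F7 | step 9 | C8 ynone | CC(C)(C)[Si](C)(C)OC/C(C#C[Si](C(C)C)(C(C)C)C(C)C)=C/C#CC(=O)C[C@]1(C)COC(C)(C)O1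
F8 | step 9 | (8S)-propargylic alcohol | CC(C)(C)[Si](C)(C)OC/C(C#C[Si](C(C)C)(C(C)C)C(C)C)=C/C#C[C@@H](O)C[C@]1(C)COC(C)(C)O1
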